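The disconnection on which everything rests is C4–C4a of the chromanone ring C. The precursor is the open-chain (S)-3-aryl-3-aryloxypropanoic acid 18, which already holds the C2 stereocentre, the O1–C8a ether and both five-carbon side chains. It is assembled convergently from a ring A phenol, methyl propiolate and a ring B boronic acid by oxa-Michael addition and asymmetric rhodium-catalysed 1,4-arylation. One intramolecular Friedel–Crafts acylation then closes ring C and completes the skeleton. It exploits C4a of ring A: the only free carbon ortho to O1 (C8 bears the prenyl group), activated by O1, C5–O and C7–O, whereas C6' of ring B is meta to both of its oxygens.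

Key step: step 10

Remark: flavanone numbering is used (ring C: O1, C2, C3, C4, C4a, C8a; ring B primed); the descriptor at C2 corresponds to (S); MOM = methoxymethyl; compounds 1, 3, 6, 8 and 10 are taken as commercial.

Step 1
Reactants: 1 phloroglucinol
Product: 2 3,5-bis(methoxymethoxy)phenol
Conditions: MOMCl (2.1 equiv), i-Pr2NEt (2.5 equiv), THF/CH2Cl2, 0 °C → rt; chromatography
Reagents that add atoms: chloromethyl methyl ether, COCCl
Why: O-alkylation of the threefold-symmetric triphenol with a limited amount of reagent should give the bis-ether as the main, separable component of a statistical mixture.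

Step 2
Reactants: 2 3,5-bis(methoxymethoxy)phenol; 3 prenyl bromide (1-bromo-3-methylbut-2-ene)
Product: 5 3,5-bis(methoxymethoxy)-2-(3-methylbut-2-en-1-yl)phenol, via sodium phenoxide 4 (not isolated)
Conditions: NaH (1.0 equiv), toluene, 0 °C; then prenyl bromide, rt
Reagents that add atoms: none
Why: ortho-C-alkylation of a tight sodium phenoxide ion pair in a non-polar solvent; the two ortho carbons are equivalent, and the para carbon between the two MOM ethers is hindered and not served by sodium-directed delivery.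

Step 3
Reactants: 5 3,5-bis(methoxymethoxy)-2-(3-methylbut-2-en-1-yl)phenol; 6 methyl propiolate
Product: 7 methyl (2E)-3-[3,5-bis(methoxymethoxy)-2-(3-methylbut-2-en-1-yl)phenoxy]prop-2-enoate
Conditions: DABCO (10 mol%), CH2Cl2, 0 °C → rt
Reagents that add atoms: none
Why: amine-catalysed oxa-Michael addition of a phenol to an ynoate, which should give the (E)-β-aryloxyacrylate.

Step 4
Reactants: 8 4-bromoresorcinol (4-bromobenzene-1,3-diol)
Product: 9 1-bromo-2,4-bis(methoxymethoxy)benzene
Conditions: MOMCl (2.5 equiv), i-Pr2NEt (3 equiv), CH2Cl2, 0 °C → rt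
Reagents that add atoms: chloromethyl methyl ether, COCCl
Why: exhaustive O-alkylation; MOM ethers tolerate the later organolithium, palladium, rhodium and hydroxide steps and leave together with those of ring A at the end.

Step 5
Reactants: 9 1-bromo-2,4-bis(methoxymethoxy)benzene; 10 prenylboronic acid pinacol ester [4,4,5,5-tetramethyl-2-(3-methylbut-2-en-1-yl)-1,3,2-dioxaborolane]
Product: 11 2,4-bis(methoxymethoxy)-1-(2-methylbut-3-en-2-yl)benzene
Conditions: Pd(OAc)2 (3 mol%), 1,1'-bis(di-tert-butylphosphino)ferrocene (4 mol%), K3PO4, THF/H2O, 60 °C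
Reagents that add atoms: none
Why: γ-selective (branched) Suzuki–Miyaura coupling of a 3,3-disubstituted allylboronate; SE2' transmetalation places palladium on the tertiary carbon, and the bulky electron-rich ligand should force reductive elimination before the allyl group isomerises, giving the 1,1-dimethylallyl arene.

Step 6
Reactants: 11 2,4-bis(methoxymethoxy)-1-(2-methylbut-3-en-2-yl)benzene
Product: 12 1-bromo-2,4-bis(methoxymethoxy)-5-(2-methylbut-3-en-2-yl)benzene
Conditions: NBS (1.05 equiv), MeCN, 0 °C, dark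
Reagents that add atoms: N-bromosuccinimide, O=C1CCC(=O)N1Br
Why: electrophilic aromatic bromination at the carbon para to one MOM ether and ortho to the other (the carbon between the two ethers is hindered) should be much faster than attack on the monosubstituted alkene.

Step 7
Reactants: 12 1-bromo-2,4-bis(methoxymethoxy)-5-(2-methylbut-3-en-2-yl)benzene
Product: 15 [2,4-bis(methoxymethoxy)-5-(2-methylbut-3-en-2-yl)phenyl]boronic acid, via aryllithium 13 (not isolated), via lithium aryltrimethoxyborate 14 (not isolated)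
Conditions: n-BuLi (1.05 equiv), THF, −78 °C; B(OMe)3, −78 °C → rt; aq. NH4Cl
Reagents that add atoms: trimethyl borate, COB(OC)OC; water, O
Why: bromine–lithium exchange (the aryllithium is stabilised by the ortho MOM ether), borate formation and hydrolysis.

Step 8
Reactants: 7 methyl (2E)-3-[3,5-bis(methoxymethoxy)-2-(3-methylbut-2-en-1-yl)phenoxy]prop-2-enoate; 15 [2,4-bis(methoxymethoxy)-5-(2-methylbut-3-en-2-yl)phenyl]boronic acid
Product: 16 methyl (3S)-3-[2,4-bis(methoxymethoxy)-5-(2-methylbut-3-en-2-yl)phenyl]-3-[3,5-bis(methoxymethoxy)-2-(3-methylbut-2-en-1-yl)phenoxy]propanoate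
Conditions: [RhCl(C2H4)2]2 (2.5 mol%), (R,R)-Ph-bod* [(1R,4R)-2,5-diphenylbicyclo[2.2.2]octa-2,5-diene] (5.5 mol%), KOH (0.2 equiv), 15 (2.5 equiv), dioxane/H2O 10:1, 40 °C
Reagents that add atoms: none
Why: Proposed new method: the Hayashi–Miyaura asymmetric 1,4-arylation (closest known cases: β-phthalimidoacrylates and the cyclic β-aryloxy enone chromone) is extended to an acyclic (E)-β-aryloxyacrylate; aryl transfer from boron to rhodium, carborhodation of the acrylate and fast protonolysis of the oxa-π-allylrhodium by water should outrun β-aryloxide elimination, and the (R,R)-diene, which binds enoates through their α-Re face, should deliver the aryl group to the Re face of C3 and so set the (S)-centre that becomes C2.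

Step 9
Reactants: 16 methyl (3S)-3-[2,4-bis(methoxymethoxy)-5-(2-methylbut-3-en-2-yl)phenyl]-3-[3,5-bis(methoxymethoxy)-2-(3-methylbut-2-en-1-yl)phenoxy]propanoate
Product: 18 (3S)-3-[2,4-bis(methoxymethoxy)-5-(2-methylbut-3-en-2-yl)phenyl]-3-[3,5-bis(methoxymethoxy)-2-(3-methylbut-2-en-1-yl)phenoxy]propanoic acid, via lithium carboxylate 17 (not isolated)
Conditions: LiOH·H2O (3 equiv), THF/MeOH/H2O 3:1:1, 0 °C → rt; then 0.5 M HCl to pH 5 at 0 °C
Reagents that add atoms: lithium hydroxide, [Li+].[OH-]
Why: saponification by acyl–oxygen cleavage is much faster than α-deprotonation, so the β-aryloxy group should not be lost by E1cB elimination and the stereocentre is not touched.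

Step 10
Reactants: 18 (3S)-3-[2,4-bis(methoxymethoxy)-5-(2-methylbut-3-en-2-yl)phenyl]-3-[3,5-bis(methoxymethoxy)-2-(3-methylbut-2-en-1-yl)phenoxy]propanoic acid
Product: 21 (2S)-5,7-bis(methoxymethoxy)-2-[2,4-bis(methoxymethoxy)-5-(2-methylbut-3-en-2-yl)phenyl]-8-(3-methylbut-2-en-1-yl)-2,3-dihydro-4H-chromen-4-one, via acid chloride 19 (not isolated), via acyl triflate 20 (not isolated)
Conditions: Ghosez's reagent (1-chloro-N,N,2-trimethylprop-1-en-1-amine, 1.2 equiv), CH2Cl2, 0 °C; then added to AgOTf (1.5 equiv), 2,6-di-tert-butyl-4-methylpyridine (2 equiv), CH2Cl2 (0.01 M), −78 → −40 °C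
Reagents that add atoms: none
Why: The acid chloride, formed under neutral conditions, is turned by AgOTf into the mixed carboxylic–triflic anhydride, which acylates C4a of ring A and rearomatises by giving up a proton to the hindered pyridine; this is an intramolecular Friedel–Crafts acylation, the classical closure of 3-aryloxypropanoic acids to chroman-4-ones. Ring C (O1, C2, C3, C4, C4a, C8a) closes by 6-exo-trig attack of C4a on the acyl carbon. No stereocentre is formed; C2 is a spectator, and its configuration should be kept because the medium is cold and buffered, so that the electron-rich benzylic C2–O1 bond does not ionise. Regioselectivity is secured by the substrate: of the two carbons ortho to O1 only C4a is free (C8 carries the prenyl group), and C4a is activated by O1 and C5–O (ortho) and by C7–O (para). Chemoselectivity is needed against C6' of ring B (five-membered indanone closure), which is meta to both ring B oxygens, against capture of the acyl carbon by the 2'-MOM oxygen, which should be reversible at −78 °C, and against intermolecular acylation of the alkenes, which high dilution suppresses.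

Step 11
Reactants: 21 (2S)-5,7-bis(methoxymethoxy)-2-[2,4-bis(methoxymethoxy)-5-(2-methylbut-3-en-2-yl)phenyl]-8-(3-methylbut-2-en-1-yl)-2,3-dihydro-4H-chromen-4-one
Product: 22 (2S)-2-[2,4-dihydroxy-5-(2-methylbut-3-en-2-yl)phenyl]-5,7-dihydroxy-8-(3-methylbut-2-en-1-yl)-2,3-dihydro-4H-chromen-4-one (AChE-IN-17)
Conditions: 3 M aq. HCl/MeOH (1:5), 45 °C
Reagents that add atoms: none
Why: acid-catalysed methanolysis of the four aryl MOM acetals, the usual unmasking of prenylated flavanones; no base is present, so C2 should not racemise through ring opening to the chalcone.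

Compound list
1 | phloroglucinol (benzene-1,3,5-triol) | Oc1cc(O)cc(O)c1 | starting material
2 | 3,5-bis(methoxymethoxy)phenol | COCOc1cc(O)cc(OCOC)c1 | intermediate
3 | prenyl bromide (1-bromo-3-methylbut-2-ene) | CC(C)=CCBr | starting material
4 | sodium 3,5-bis(methoxymethoxy)phenoxide | [Na+].[O-]c1cc(OCOC)cc(OCOC)c1 | intermediate (not isolated)
5 | 3,5-bis(methoxymethoxy)-2-(3-methylbut-2-en-1-yl)phenol | CC(C)=CCc1c(O)cc(OCOC)cc1OCOC | intermediate
6 | methyl propiolate | C#CC(=O)OC | starting material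
7 | methyl (2E)-3-[3,5-bis(methoxymethoxy)-2-(3-methylbut-2-en-1-yl)phenoxy]prop-2-enoate | COC(=O)/C=C/Oc1cc(OCOC)cc(OCOC)c1CC=C(C)C | intermediate
8 | 4-bromoresorcinol (4-bromobenzene-1,3-diol) | Oc1ccc(Br)c(O)c1 | starting material
9 | 1-bromo-2,4-bis(methoxymethoxy)benzene | COCOc1ccc(Br)c(OCOC)c1 | intermediate
10 | prenylboronic acid pinacol ester | CC(C)=CCB1OC(C)(C)C(C)(C)O1 | starting material
11 | 2,4-bis(methoxymethoxy)-1-(2-methylbut-3-en-2-yl)benzene | C=CC(C)(C)c1ccc(OCOC)cc1OCOC | intermediate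
12 | 1-bromo-2,4-bis(methoxymethoxy)-5-(2-methylbut-3-en-2-yl)benzene | C=CC(C)(C)c1cc(Br)c(OCOC)cc1OCOC | intermediate
13 | [2,4-bis(methoxymethoxy)-5-(2-methylbut-3-en-2-yl)phenyl]lithium | [Li]c1cc(C(C)(C)C=C)c(OCOC)cc1OCOC | intermediate (not isolated)
14 | lithium [2,4-bis(methoxymethoxy)-5-(2-methylbut-3-en-2-yl)phenyl]trimethoxyborate | [Li+].CO[B-](OC)(OC)c1cc(C(C)(C)C=C)c(OCOC)cc1OCOC | intermediate (not isolated)
15 | [2,4-bis(methoxymethoxy)-5-(2-methylbut-3-en-2-yl)phenyl]boronic acid | OB(O)c1cc(C(C)(C)C=C)c(OCOC)cc1OCOC | intermediate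
16 | methyl (3S)-3-[2,4-bis(methoxymethoxy)-5-(2-methylbut-3-en-2-yl)phenyl]-3-[3,5-bis(methoxymethoxy)-2-(3-methylbut-2-en-1-yl)phenoxy]propanoate | C=CC(C)(C)c1cc([C@@H](Oc2cc(OCOC)cc(OCOC)c2CC=C(C)C)CC(=O)OC)c(OCOC)cc1OCOC | intermediate
17 | lithium (3S)-3-[2,4-bis(methoxymethoxy)-5-(2-methylbut-3-en-2-yl)phenyl]-3-[3,5-bis(methoxymethoxy)-2-(3-methylbut-2-en-1-yl)phenoxy]propanoate | C=CC(C)(C)c1cc([C@@H](Oc2cc(OCOC)cc(OCOC)c2CC=C(C)C)CC(=O)[O-])c(OCOC)cc1OCOC.[Li+] | intermediate (not isolated)
18 | (3S)-3-[2,4-bis(methoxymethoxy)-5-(2-methylbut-3-en-2-yl)phenyl]-3-[3,5-bis(methoxymethoxy)-2-(3-methylbut-2-en-1-yl)phenoxy]propanoic acid | C=CC(C)(C)c1cc([C@@H](Oc2cc(OCOC)cc(OCOC)c2CC=C(C)C)CC(=O)O)c(OCOC)cc1OCOC | intermediate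
19 | (3S)-3-[2,4-bis(methoxymethoxy)-5-(2-methylbut-3-en-2-yl)phenyl]-3-[3,5-bis(methoxymethoxy)-2-(3-methylbut-2-en-1-yl)phenoxy]propanoyl chloride | C=CC(C)(C)c1cc([C@@H](Oc2cc(OCOC)cc(OCOC)c2CC=C(C)C)CC(=O)Cl)c(OCOC)cc1OCOC | intermediate (not isolated)
20 | (3S)-3-[2,4-bis(methoxymethoxy)-5-(2-methylbut-3-en-2-yl)phenyl]-3-[3,5-bis(methoxymethoxy)-2-(3-methylbut-2-en-1-yl)phenoxy]propanoic trifluoromethanesulfonic anhydride | C=CC(C)(C)c1cc([C@@H](Oc2cc(OCOC)cc(OCOC)c2CC=C(C)C)CC(=O)OS(=O)(=O)C(F)(F)F)c(OCOC)cc1OCOC | intermediate (not isolated)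
21 | (2S)-5,7-bis(methoxymethoxy)-2-[2,4-bis(methoxymethoxy)-5-(2-methylbut-3-en-2-yl)phenyl]-8-(3-methylbut-2-en-1-yl)-2,3-dihydro-4H-chromen-4-one | C=CC(C)(C)c1cc([C@@H]2CC(=O)c3c(OCOC)cc(OCOC)c(CC=C(C)C)c3O2)c(OCOC)cc1OCOC | intermediate
22 | (2S)-2-[2,4-dihydroxy-5-(2-methylbut-3-en-2-yl)phenyl]-5,7-dihydroxy-8-(3-methylbut-2-en-1-yl)-2,3-dihydro-4H-chromen-4-one (AChE-IN-17) | C=CC(C)(C)c1cc([C@@H]2CC(=O)c3c(O)cc(O)c(CC=C(C)C)c3O2)c(O)cc1O | target

Total step count: 11. Longest linear sequence: 8 steps (steps 4, 5, 6, 7, 8, 9, 10, 11).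

Steps most likely to fail

1. Step 8 (proposed new method). What may go wrong: slow carborhodation of the push–pull acrylate, β-aryloxide elimination from the rhodium enolate, protodeboronation of the electron-rich boronic acid, or poor facial selectivity. Fallback with known chemistry, setting out from phenol 5 and coming back at 21: ring opening of β-propiolactone by the potassium phenoxide of 5 (t-BuOK, THF, then mild acid) should give 3-[3,5-bis(methoxymethoxy)-2-(3-methylbut-2-en-1-yl)phenoxy]propanoic acid F1. The protocol of step 10 carries it through 3-[3,5-bis(methoxymethoxy)-2-(3-methylbut-2-en-1-yl)phenoxy]propanoyl chloride F2 and the corresponding carboxylic–triflic anhydride F3 to 5,7-bis(methoxymethoxy)-8-(3-methylbut-2-en-1-yl)-2,3-dihydro-4H-chromen-4-one F4. This is the same C4–C4a closure, now on an achiral acid that has no benzylic ether. Dehydrogenation with IBX (DMSO, 70 °C) gives 5,7-bis(methoxymethoxy)-8-(3-methylbut-2-en-1-yl)-4H-chromen-4-one F5. The established asymmetric 1,4-addition of arylboronic acids to chromones then adds 15 to F5 and returns to the route at 21. Conditions for that addition: Pd(OCOCF3)2, (R)-4-tert-butyl-2-(pyridin-2-yl)-4,5-dihydrooxazole (the ligand enantiomer expected to give 2S), NH4PF6, H2O, ClCH2CH2Cl, 60 °C.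

2. Step 10 (key step). What may go wrong: acid-triggered ionisation of the benzylic C2–O1 bond (racemisation or loss of the ring A phenol), capture of the acyl carbon by the 2'-MOM oxygen with loss of the MOM group (lactonisation), or cleavage of MOM ethers by the silver salt or the acyl triflate. Fallback, setting out from acid 18 and coming back at 21: acylium chemistry is replaced by electrophilic amide activation in a base-buffered medium. Coupling with dimethylamine (EDC·HCl, HOBt, Me2NH·HCl, i-Pr2NEt, CH2Cl2, 0 °C) gives (3S)-3-[2,4-bis(methoxymethoxy)-5-(2-methylbut-3-en-2-yl)phenyl]-3-[3,5-bis(methoxymethoxy)-2-(3-methylbut-2-en-1-yl)phenoxy]-N,N-dimethylpropanamide F6. Tf2O and 2-fluoropyridine (CH2Cl2, −78 → 0 °C) should then effect a Vilsmeier–Haack-type closure onto C4a to (2S)-N-{5,7-bis(methoxymethoxy)-2-[2,4-bis(methoxymethoxy)-5-(2-methylbut-3-en-2-yl)phenyl]-8-(3-methylbut-2-en-1-yl)-2,3-dihydro-4H-chromen-4-ylidene}-N-methylmethanaminium triflate F7. Hydrolysis with aq. NaHCO3 gives 21.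

3. Step 5. What may go wrong: isomerisation of the allylpalladium intermediate before reductive elimination, which leads to the linear prenyl isomer, or protodeboronation of the allylboronate. Fallback, setting out from bromide 9 and coming back at 11: the quaternary carbon is built without an allyl-metal species. Palladium-catalysed α-arylation of 2-methylpropanal with 9 (Pd(OAc)2, rac-BINAP, Cs2CO3, dioxane, 80 °C) gives 2-[2,4-bis(methoxymethoxy)phenyl]-2-methylpropanal F8. Wittig methylenation (Ph3PCH3Br, KOt-Bu, THF, 0 °C → rt) then gives 11.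

Further compounds
F1 | step 8 | 3-[3,5-bis(methoxymethoxy)-2-(3-methylbut-2-en-1-yl)phenoxy]propanoic acid | OC(=O)CCOc1cc(OCOC)cc(OCOC)c1CC=C(C)C
F2 | step 8 | 3-[3,5-bis(methoxymethoxy)-2-(3-methylbut-2-en-1-yl)phenoxy]propanoyl chloride | O=C(Cl)CCOc1cc(OCOC)cc(OCOC)c1CC=C(C)C
F3 | step 8 | 3-[3,5-bis(methoxymethoxy)-2-(3-methylbut-2-en-1-yl)phenoxy]propanoic trifluoromethanesulfonic anhydride | O=C(CCOc1cc(OCOC)cc(OCOC)c1CC=C(C)C)OS(=O)(=O)C(F)(F)F
F4 | step 8 | 5,7-bis(methoxymethoxy)-8-(3-methylbut-2-en-1-yl)-2,3-dihydro-4H-chromen-4-one | O=C1CCOc2c(CC=C(C)C)c(OCOC)cc(OCOC)c12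
F5 | step 8 | 5,7-bis(methoxymethoxy)-8-(3-methylbut-2-en-1-yl)-4H-chromen-4-one | O=c1ccoc2c(CC=C(C)C)c(OCOC)cc(OCOC)c12
F6 | step 10 | (3S)-3-[2,4-bis(methoxymethoxy)-5-(2-methylbut-3-en-2-yl)phenyl]-3-[3,5-bis(methoxymethoxy)-2-(3-methylbut-2-en-1-yl)phenoxy]-N,N-dimethylpropanamide | C=CC(C)(C)c1cc([C@@H](Oc2cc(OCOC)cc(OCOC)c2CC=C(C)C)CC(=O)N(C)C)c(OCOC)cc1OCOC
F7 | step 10 | (2S)-N-{5,7-bis(methoxymethoxy)-2-[2,4-bis(methoxymethoxy)-5-(2-methylbut-3-en-2-yl)phenyl]-8-(3-methylbut-2-en-1-yl)-2,3-dihydro-4H-chromen-4-ylidene}-N-methylmethanaminium triflate | C=CC(C)(C)c1cc([C@@H]2CC(=[N+](C)C)c3c(OCOC)cc(OCOC)c(CC=C(C)C)c3O2)c(OCOC)cc1OCOC.[O-]S(=O)(=O)C(F)(F)F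
F8 | step 5 | 2-[2,4-bis(methoxymethoxy)phenyl]-2-methylpropanal | CC(C)(C=O)c1ccc(OCOC)cc1OCOC
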